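**Assumption:** the (S,S) hand of the diene ligand in step 8 is taken to deliver the aryl group to the Si face of the enone β-carbon; if the first assay shows the opposite sense, the (R,R) ligand is used in the same way.

## Retrosynthetic overview

1. In pyran ring C the ring B aryl on C2, the hydroxyl on C3 and the ring D aryl on C4 alternate faces (2R,3S,4R) and O1 is bonded to C2. H-2 and O-3 are therefore cis to each other and anti to the C4 aryl, which is the outcome of a syn hydroboration of an O1–C2=C3 enol ether.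
2. C3–O and C2–H are disconnected to a 2,4-diaryl-4H-chromene whose only stereocentre is C4; ring C is then opened at O1–C2 to an o-hydroxyaryl β,β-diaryl ketone.
3. C4–C1' (ring D) is disconnected by rhodium-catalysed asymmetric 1,4-arylation of a retrochalcone, and C3=C4 by Claisen–Schmidt condensation of a ring A aldehyde with a ring B acetophenone.
4. Rings A, B and D are purchased. Ring C is the only ring formed (O1–C2 closure, before the hydroboration), and five benzyl ethers are removed together at the end.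

Key step: step 11

## Route

Step 1
Reactants: 1 2,4-dihydroxybenzaldehyde
Product: 2 4-(benzyloxy)-2-hydroxybenzaldehyde
Conditions: BnBr (1.05 equiv), NaHCO3, KI (cat.), MeCN, 80 °C
Reagents that add atoms: benzyl bromide, BrCc1ccccc1
Why: Williamson etherification is selective for O-4 because the 4-OH is the more acidic phenol while the 2-OH is held in a hydrogen bond to the formyl group and is not deprotonated by the weak base.

Step 2
Reactants: 2 4-(benzyloxy)-2-hydroxybenzaldehyde
Product: 3 4-(benzyloxy)-2-(methoxymethoxy)benzaldehyde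
Conditions: NaH, MOMCl, DMF, 0 °C to rt
Reagents that add atoms: chloromethyl methyl ether, COCCl
Why: O-alkylation of the sodium phenoxide masks the future O1 as an acetal that mild acid can later remove without touching benzyl ethers.

Step 3
Reactants: 4 3',4'-dihydroxyacetophenone
Product: 5 1-[3,4-bis(benzyloxy)phenyl]ethan-1-one
Conditions: BnBr (2.3 equiv), K2CO3, DMF, 60 °C
Reagents that add atoms: benzyl bromide, BrCc1ccccc1
Why: Double Williamson etherification of the catechol gives the ring B ketone that supplies C2 and C3, with both phenols protected against base and borane.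

Step 4
Reactants: 3 4-(benzyloxy)-2-(methoxymethoxy)benzaldehyde; 5 1-[3,4-bis(benzyloxy)phenyl]ethan-1-one
Product: 7 (E)-1-[3,4-bis(benzyloxy)phenyl]-3-[4-(benzyloxy)-2-(methoxymethoxy)phenyl]prop-2-en-1-one, via aldol adduct 6 (not isolated)
Conditions: KOH (aq. 50%), EtOH/THF, rt
Reagents that add atoms: none
Why: Claisen–Schmidt condensation: the enolate of 5 adds to the non-enolisable aldehyde 3 and E1cB loss of water from 6 gives the thermodynamically favoured (E)-enone, forming C3=C4 with the ketone carbon as the future C2.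

Step 5
Reactants: 8 2-methoxyresorcinol
Product: 9 1,3-bis(benzyloxy)-2-methoxybenzene
Conditions: BnBr (2.3 equiv), K2CO3, DMF, 60 °C
Reagents that add atoms: benzyl bromide, BrCc1ccccc1
Why: Double Williamson etherification protects both ring D phenols with the same group used on rings A and B, so one final hydrogenolysis frees them all.

Step 6
Reactants: 9 1,3-bis(benzyloxy)-2-methoxybenzene
Product: 10 1-bromo-2,4-bis(benzyloxy)-3-methoxybenzene
Conditions: NBS (1.0 equiv), MeCN, 0 °C to rt, dark
Reagents that add atoms: N-bromosuccinimide, O=C1CCC(=O)N1Br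
Why: Electrophilic aromatic bromination goes to C4, which is para to one benzyloxy group and ortho to the other, whereas C5 is meta to both and the flanked methoxy group is twisted out of conjugation; one equivalent of NBS should stop at the monobromide.

Step 7
Reactants: 10 1-bromo-2,4-bis(benzyloxy)-3-methoxybenzene
Product: 13 [2,4-bis(benzyloxy)-3-methoxyphenyl]boronic acid, via aryllithium 11 (not isolated), via lithium aryltriisopropoxyborate 12 (not isolated)
Conditions: B(OiPr)3 (1.5 equiv) present, n-BuLi (1.1 equiv), THF/toluene, −78 °C; then 1 M HCl, 0 °C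
Reagents that add atoms: triisopropyl borate, CC(C)OB(OC(C)C)OC(C)C; water, O
Why: Bromine–lithium exchange is faster than any attack on the benzyl ethers at −78 °C, and trapping of 11 by the borate as it forms followed by hydrolysis of 12 gives the boronic acid at the carbon that will bond to C4.

Step 8
Reactants: 7 (E)-1-[3,4-bis(benzyloxy)phenyl]-3-[4-(benzyloxy)-2-(methoxymethoxy)phenyl]prop-2-en-1-one; 13 [2,4-bis(benzyloxy)-3-methoxyphenyl]boronic acid
Product: 14 (3S)-1-[3,4-bis(benzyloxy)phenyl]-3-[2,4-bis(benzyloxy)-3-methoxyphenyl]-3-[4-(benzyloxy)-2-(methoxymethoxy)phenyl]propan-1-one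
Conditions: [RhCl(C2H4)2]2 (2.5 mol%), (S,S)-Ph-bod* [(1S,4S)-2,5-diphenylbicyclo[2.2.2]octa-2,5-diene, 5.5 mol%], 13 (2.5 equiv), KOH aq. (0.5 equiv), 1,4-dioxane/H2O 10:1, 40 °C, Ar; ee assay by chiral HPLC, recrystallisation if needed
Reagents that add atoms: none
Why: Hayashi–Miyaura asymmetric 1,4-addition: transmetallation gives an aryl complex of monovalent rhodium on the C2-symmetric diene, the (E)-enone inserts with the ligand selecting the Si face of the β-carbon, and hydrolysis of the oxa-π-allyl rhodium species releases the ketone, so the catalyst alone sets C4 however alike the two aryl groups are.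

Step 9
Reactants: 14 (3S)-1-[3,4-bis(benzyloxy)phenyl]-3-[2,4-bis(benzyloxy)-3-methoxyphenyl]-3-[4-(benzyloxy)-2-(methoxymethoxy)phenyl]propan-1-one
Product: 15 (3S)-1-[3,4-bis(benzyloxy)phenyl]-3-[2,4-bis(benzyloxy)-3-methoxyphenyl]-3-[4-(benzyloxy)-2-hydroxyphenyl]propan-1-one
Conditions: conc. HCl (cat.), MeOH/THF, 45 °C, Ar
Reagents that add atoms: none
Why: Acid-catalysed methanolysis of the aryl MOM acetal frees only the ring A phenol that will become O1; benzyl ethers and the ketone are stable to these conditions and the benzhydrylic C4 is not enolisable.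

Step 10
Reactants: 15 (3S)-1-[3,4-bis(benzyloxy)phenyl]-3-[2,4-bis(benzyloxy)-3-methoxyphenyl]-3-[4-(benzyloxy)-2-hydroxyphenyl]propan-1-one
Product: 17 (4S)-7-(benzyloxy)-2-[3,4-bis(benzyloxy)phenyl]-4-[2,4-bis(benzyloxy)-3-methoxyphenyl]-4H-chromene, via cyclic hemiketal 16 (not isolated)
Conditions: PPTS (10 mol%), toluene, 4 Å MS, 70 °C, Ar, dark; Et3N quench, filtration through basic alumina, used at once
Reagents that add atoms: none
Why: Cyclodehydration: the phenol adds to the ketone (6-exo O1–C2 closure) to give hemiketal 16, whose acid-catalysed loss of water through the 2-aryl oxocarbenium ion gives the enol ether conjugated with ring B, with C4 untouched provided oxidants and strong acid are kept out.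

Step 11
Reactants: 17 (4S)-7-(benzyloxy)-2-[3,4-bis(benzyloxy)phenyl]-4-[2,4-bis(benzyloxy)-3-methoxyphenyl]-4H-chromene
Product: 19 (2R,3S,4S)-7-(benzyloxy)-2-[3,4-bis(benzyloxy)phenyl]-4-[2,4-bis(benzyloxy)-3-methoxyphenyl]chroman-3-ol, via C3 alkylborane 18 (not isolated)
Conditions: BH3·THF (3 equiv), THF, 0 °C to rt; then 3 M NaOH, 30% H2O2, 0 °C
Reagents that add atoms: hydrogen peroxide, OO
Why: Borane adds across C2=C3 through a concerted four-centre transition state, boron to C3 and hydride to C2, and alkaline peroxide then replaces boron by oxygen through a 1,2-shift of C3 from boron to oxygen with retention (hydroboration–oxidation of a cyclic enol ether, as practised on glycals and 2-aryl-4H-chromenes). No ring is closed in this step; ring C is already in place from step 10. C3 is set by the face of boron delivery and C2 by the syn-delivered hydride, so H-2 and O-3 end up cis and the ring B aryl trans to the hydroxyl (2,3-trans), while the face is chosen by the C4 stereocentre, whose ring D aryl sits pseudoaxial on the shallow boat of the 4H-chromene (avoiding the peri H-5) and screens its own side, giving 3,4-trans. The step needs regioselectivity for boron at C3 and anti facial selectivity: the first follows from O1 lone-pair donation, which makes C3 the nucleophilic terminus and C2 (also benzylic to ring B) the carbon that accepts hydride, the second from the pseudoaxial C4 aryl. C2=C3 is the only alkene and all phenols are benzyl ethers inert to borane; the oxidation is run cold and at once because the equatorial C3–B bond is antiperiplanar to C2–O1 and could otherwise eliminate with ring opening.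

Step 12
Reactants: 19 (2R,3S,4S)-7-(benzyloxy)-2-[3,4-bis(benzyloxy)phenyl]-4-[2,4-bis(benzyloxy)-3-methoxyphenyl]chroman-3-ol
Product: 20 (2R,3S,4R)-2-(3,4-dihydroxyphenyl)-4-(2,4-dihydroxy-3-methoxyphenyl)chromane-3,7-diol (CNP0124388.1)
Conditions: H2 (1 atm), Pd(OH)2/C, THF/MeOH 1:1, rt, no acid; filtration and concentration under Ar
Reagents that add atoms: none
Why: Hydrogenolysis cleaves the five benzyl aryl ethers while the ring D methyl ether, the C2–O1 bond and the three stereocentres are untouched under neutral conditions; the C4 descriptor changes from S to R only because the free 2'-OH lowers the CIP rank of ring D below C4a, with no change in geometry.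

## Compound list

1 | 2,4-dihydroxybenzaldehyde | O=Cc1ccc(O)cc1O | starting material
2 | 4-(benzyloxy)-2-hydroxybenzaldehyde | O=Cc1ccc(OCc2ccccc2)cc1O | intermediate
3 | 4-(benzyloxy)-2-(methoxymethoxy)benzaldehyde | COCOc1cc(OCc2ccccc2)ccc1C=O | intermediate
4 | 3',4'-dihydroxyacetophenone | CC(=O)c1ccc(O)c(O)c1 | starting material
5 | 1-[3,4-bis(benzyloxy)phenyl]ethan-1-one | CC(=O)c1ccc(OCc2ccccc2)c(OCc2ccccc2)c1 | intermediate
6 | aldol adduct: 1-[3,4-bis(benzyloxy)phenyl]-3-[4-(benzyloxy)-2-(methoxymethoxy)phenyl]-3-hydroxypropan-1-one (racemic) | COCOc1cc(OCc2ccccc2)ccc1C(O)CC(=O)c1ccc(OCc2ccccc2)c(OCc2ccccc2)c1 | intermediate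
7 | (E)-1-[3,4-bis(benzyloxy)phenyl]-3-[4-(benzyloxy)-2-(methoxymethoxy)phenyl]prop-2-en-1-one | COCOc1cc(OCc2ccccc2)ccc1/C=C/C(=O)c1ccc(OCc2ccccc2)c(OCc2ccccc2)c1 | intermediate
8 | 2-methoxyresorcinol (2-methoxybenzene-1,3-diol) | COc1c(O)cccc1O | starting material
9 | 1,3-bis(benzyloxy)-2-methoxybenzene | COc1c(OCc2ccccc2)cccc1OCc1ccccc1 | intermediate
10 | 1-bromo-2,4-bis(benzyloxy)-3-methoxybenzene | COc1c(OCc2ccccc2)ccc(Br)c1OCc1ccccc1 | intermediate
11 | aryllithium: [2,4-bis(benzyloxy)-3-methoxyphenyl]lithium | [Li]c1ccc(OCc2ccccc2)c(OC)c1OCc1ccccc1 | intermediate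
12 | lithium aryltriisopropoxyborate: lithium [2,4-bis(benzyloxy)-3-methoxyphenyl]tri(propan-2-yloxy)borate | [Li+].COc1c(OCc2ccccc2)ccc([B-](OC(C)C)(OC(C)C)OC(C)C)c1OCc1ccccc1 | intermediate
13 | [2,4-bis(benzyloxy)-3-methoxyphenyl]boronic acid | COc1c(OCc2ccccc2)ccc(B(O)O)c1OCc1ccccc1 | intermediate
14 | (3S)-1-[3,4-bis(benzyloxy)phenyl]-3-[2,4-bis(benzyloxy)-3-methoxyphenyl]-3-[4-(benzyloxy)-2-(methoxymethoxy)phenyl]propan-1-one | COc1c(OCc2ccccc2)ccc([C@@H](CC(=O)c2ccc(OCc3ccccc3)c(OCc3ccccc3)c2)c2ccc(OCc3ccccc3)cc2OCOC)c1OCc1ccccc1 | intermediate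
15 | (3S)-1-[3,4-bis(benzyloxy)phenyl]-3-[2,4-bis(benzyloxy)-3-methoxyphenyl]-3-[4-(benzyloxy)-2-hydroxyphenyl]propan-1-one | COc1c(OCc2ccccc2)ccc([C@@H](CC(=O)c2ccc(OCc3ccccc3)c(OCc3ccccc3)c2)c2ccc(OCc3ccccc3)cc2O)c1OCc1ccccc1 | intermediate
16 | cyclic hemiketal: (4S)-7-(benzyloxy)-2-[3,4-bis(benzyloxy)phenyl]-4-[2,4-bis(benzyloxy)-3-methoxyphenyl]chroman-2-ol (C2 epimers) | COc1c(OCc2ccccc2)ccc([C@@H]2c3ccc(OCc4ccccc4)cc3OC(O)(c3ccc(OCc4ccccc4)c(OCc4ccccc4)c3)C2)c1OCc1ccccc1 | intermediate
17 | (4S)-7-(benzyloxy)-2-[3,4-bis(benzyloxy)phenyl]-4-[2,4-bis(benzyloxy)-3-methoxyphenyl]-4H-chromene | COc1c(OCc2ccccc2)ccc([C@@H]2c3ccc(OCc4ccccc4)cc3OC(c3ccc(OCc4ccccc4)c(OCc4ccccc4)c3)=C2)c1OCc1ccccc1 | intermediate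
18 | C3 alkylborane: 3-boranyl-7-(benzyloxy)-2-[3,4-bis(benzyloxy)phenyl]-4-[2,4-bis(benzyloxy)-3-methoxyphenyl]chromane, boron and H-2 cis, both anti to the C4 aryl | COc1c(OCc2ccccc2)ccc([C@@H]2c3ccc(OCc4ccccc4)cc3O[C@H](c3ccc(OCc4ccccc4)c(OCc4ccccc4)c3)[C@H]2B)c1OCc1ccccc1 | intermediate
19 | (2R,3S,4S)-7-(benzyloxy)-2-[3,4-bis(benzyloxy)phenyl]-4-[2,4-bis(benzyloxy)-3-methoxyphenyl]chroman-3-ol (2,3-trans-3,4-trans) | COc1c(OCc2ccccc2)ccc([C@@H]2c3ccc(OCc4ccccc4)cc3O[C@H](c3ccc(OCc4ccccc4)c(OCc4ccccc4)c3)[C@H]2O)c1OCc1ccccc1 | intermediate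
20 | (2R,3S,4R)-2-(3,4-dihydroxyphenyl)-4-(2,4-dihydroxy-3-methoxyphenyl)chromane-3,7-diol (CNP0124388.1) | COc1c(O)ccc([C@@H]2c3ccc(O)cc3O[C@H](c3ccc(O)c(O)c3)[C@H]2O)c1O | target

## Step count and risks

Total step count: 12.
Longest linear sequence: 8 steps (steps 1, 2, 4, 8, 9, 10, 11, 12 from compound 1; the branch from compound 8 through steps 5, 6, 7 and then 8 to 12 is equally long).

**Step 8.** Insertion of the enone into the aryl–rhodium bond is slowed by the ortho substituents on both partners, so protodeboronation of the boron reagent may outrun C–C bond formation, or face selection may fall short. The fallback sets out from aldehyde 3 and bromide 10 and returns at ketone 14; it sets C4 by an auxiliary instead of a catalyst.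
- Knoevenagel–Doebner condensation of 3 with malonic acid (pyridine, cat. piperidine, 90 °C) should give (E)-3-[4-(benzyloxy)-2-(methoxymethoxy)phenyl]prop-2-enoic acid F1.
- Pivaloyl chloride/Et3N in THF converts F1 into the mixed pivalic anhydride F2, which acylates (S)-4-phenyloxazolidin-2-one (LiCl, THF) to give the N-enoyl oxazolidinone F3.
- Bromide 10 with Mg in THF gives [2,4-bis(benzyloxy)-3-methoxyphenyl]magnesium bromide F4. With CuBr·SMe2 at −40 to −20 °C, F4 should add to the chelated s-cis form of F3 from the face away from the oxazolidinone phenyl group, giving the 3,3-diarylpropanoyl oxazolidinone F5 with the C4 configuration of 14.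
- Me(MeO)NH·HCl/AlMe3 in CH2Cl2 at 0 °C turns F5 into the Weinreb amide F6 and returns the auxiliary.
- [3,4-Bis(benzyloxy)phenyl]magnesium bromide F7 (from purchased 4-bromo-1,2-bis(benzyloxy)benzene and Mg) converts F6 into 14.

**Step 11.** Once boron sits equatorial on C3 it is antiperiplanar to the C2–O1 bond, so loss of the ring A phenoxide with ring opening can compete with oxidation. Borane addition to the hindered trisubstituted enol ether may also be slow or not face-selective enough. The fallback sets out from chromene 17 and returns at 19; it puts oxygen on C3 first and the C2 hydrogen second.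
- Dimethyldioxirane in acetone/CH2Cl2 at −40 °C should epoxidise the enol ether anti to the C4 aryl to give the 2,3-epoxide F8.
- Methanol added to the same flask opens F8 at C2 to the 2-methoxychroman-3-ol F9 (C2 anomers, C3 and C4 defined).
- Et3SiH with BF3·OEt2 in CH2Cl2 at −78 °C then ionises C2 and should deliver hydride axially, cis to the C3 oxygen, so that ring B ends equatorial (the Kishi-type reduction of pyranosyl ketals), giving 19.

**Step 10.** Under protic acid the flav-2-ene can shift its double bond into conjugation with ring A, or lose hydride from the doubly benzylic C4 (disproportionation or air oxidation to the flavylium ion), which scrambles or erases C4. The electron-rich aryl ketone may also cyclise sluggishly. The fallback sets out from phenol-ketone 15 and returns at 17; it closes the ring as a storable mixed ketal and makes the double bond under amine buffer.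
- HC(OMe)3/MeOH with a trace of PPTS at rt should give the 2-methoxychromane F10 (C2 epimers).
- TMSOTf/iPr2NEt in CH2Cl2 at −20 °C (Gassman ketal-to-enol-ether elimination) removes the exocyclic methoxy group and deprotonates C3 to give 17 without free acid.

## Further compounds

F1 | step 8 | (E)-3-[4-(benzyloxy)-2-(methoxymethoxy)phenyl]prop-2-enoic acid | COCOc1cc(OCc2ccccc2)ccc1/C=C/C(O)=O
F2 | step 8 | (E)-3-[4-(benzyloxy)-2-(methoxymethoxy)phenyl]prop-2-enoic pivalic anhydride | COCOc1cc(OCc2ccccc2)ccc1/C=C/C(=O)OC(=O)C(C)(C)C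
F3 | step 8 | (4S)-3-[(E)-3-[4-(benzyloxy)-2-(methoxymethoxy)phenyl]prop-2-enoyl]-4-phenyloxazolidin-2-one | COCOc1cc(OCc2ccccc2)ccc1/C=C/C(=O)N1[C@@H](c2ccccc2)COC1=O
F4 | step 8 | [2,4-bis(benzyloxy)-3-methoxyphenyl]magnesium bromide | COc1c(OCc2ccccc2)ccc([Mg]Br)c1OCc1ccccc1
F5 | step 8 | (4S)-3-[(3S)-3-[2,4-bis(benzyloxy)-3-methoxyphenyl]-3-[4-(benzyloxy)-2-(methoxymethoxy)phenyl]propanoyl]-4-phenyloxazolidin-2-one | COc1c(OCc2ccccc2)ccc([C@@H](CC(=O)N2[C@@H](c3ccccc3)COC2=O)c2ccc(OCc3ccccc3)cc2OCOC)c1OCc1ccccc1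
F6 | step 8 | (3S)-3-[2,4-bis(benzyloxy)-3-methoxyphenyl]-3-[4-(benzyloxy)-2-(methoxymethoxy)phenyl]-N-methoxy-N-methylpropanamide | COc1c(OCc2ccccc2)ccc([C@@H](CC(=O)N(C)OC)c2ccc(OCc3ccccc3)cc2OCOC)c1OCc1ccccc1
F7 | step 8 | [3,4-bis(benzyloxy)phenyl]magnesium bromide | Br[Mg]c1ccc(OCc2ccccc2)c(OCc2ccccc2)c1
F8 | step 11 | 2,3-epoxide of 17: (4S)-7-(benzyloxy)-2-[3,4-bis(benzyloxy)phenyl]-4-[2,4-bis(benzyloxy)-3-methoxyphenyl]-2,3-epoxychromane, oxirane oxygen anti to the ring D aryl | COc1c(OCc2ccccc2)ccc([C@@H]2c3ccc(OCc4ccccc4)cc3O[C@@]4(c5ccc(OCc6ccccc6)c(OCc6ccccc6)c5)O[C@@H]24)c1OCc1ccccc1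
F9 | step 11 | (3S,4S)-7-(benzyloxy)-2-[3,4-bis(benzyloxy)phenyl]-4-[2,4-bis(benzyloxy)-3-methoxyphenyl]-2-methoxychroman-3-ol (C2 anomers) | COc1c(OCc2ccccc2)ccc([C@@H]2c3ccc(OCc4ccccc4)cc3OC(OC)(c3ccc(OCc4ccccc4)c(OCc4ccccc4)c3)[C@H]2O)c1OCc1ccccc1
F10 | step 10 | (4S)-7-(benzyloxy)-2-[3,4-bis(benzyloxy)phenyl]-4-[2,4-bis(benzyloxy)-3-methoxyphenyl]-2-methoxychromane (C2 epimers) | COc1c(OCc2ccccc2)ccc([C@@H]2c3ccc(OCc4ccccc4)cc3OC(OC)(c3ccc(OCc4ccccc4)c(OCc4ccccc4)c3)C2)c1OCc1ccccc1
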